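**Retrosynthetic overview**
1. Target ⇒ (debenzylation, Na+/H+ exchange) the ring-B-closed dibenzyl ether sulfate.
2. Ring B (last ring formed) ⇒ two-atom ring expansion of an all-trans 1,2-diarylcyclobutane: the C7–C7' bond is cut and C7' is re-bonded to the ortho carbon of ring A (four- to six-membered carbocycle).
3. The sulfate is installed before the expansion, on the C2-symmetric cyclobutane diol whose two CH2OH groups are homotopic. It then steers the expansion.
4. Cyclobutane (first ring formed, carries C8 and C8') ⇒ enantioselective head-to-head [2+2] dimerisation of one cinnamate.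
5. Cinnamate ⇒ p-cresol (aryl-C1 unit; Br2, NaOMe, BnBr) + monomethyl malonate (C2 unit).

Locants: lignan numbering. C7H2–C8(C9H2OH)–C8'(C9'H2OSO3H)–C7'H(aryl). Ring A is the fused arene, ring B the new carbocycle, ring C the pendant aryl. The target is the 9'-O-sulfate of the (7'R,8'S,8S) = (−)-lyoniresinol series, with aryl/C9' trans and C9'/C9 trans.

The sense of induction of the chiral Lewis acid in step 5, and of the diol auxiliary in its fallback, is not assigned in advance.

**Step 1**
Reactants: 1 p-cresol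
Product: 4 3,5-dibromo-4-hydroxybenzaldehyde, via 2,6-dibromo-4-methylphenol 2 (not isolated), via 2,6-dibromo-4-(dibromomethyl)phenol 3 (not isolated)
Conditions: Br2 (2.05 equiv), 1,2-dichlorobenzene, 35 °C; Br2 (2.05 equiv), 155 °C; H2O, 100 °C
Reagents that add atoms: bromine BrBr; water O
Why: Electrophilic ortho,ortho-dibromination of the phenol, thermal radical side-chain dibromination and hydrolysis of the benzal bromide, run in one pot as in the established technical process; no stereocentre.

**Step 2**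
Reactants: 4 3,5-dibromo-4-hydroxybenzaldehyde
Product: 5 syringaldehyde
Conditions: NaOMe (4 equiv), CuCl (10 mol %), DMF/MeOH, 115 °C; aq HCl work-up
Reagents that add atoms: sodium methoxide C[O-].[Na+]
Why: Copper-catalysed Ullmann-type methoxylation of both aryl bromides, a well-used route to syringaldehyde that the aldehyde tolerates.

**Step 3**
Reactants: 5 syringaldehyde
Product: 6 4-(benzyloxy)-3,5-dimethoxybenzaldehyde
Conditions: BnBr, K2CO3, DMF, 60 °C
Reagents that add atoms: benzyl bromide BrCc1ccccc1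
Why: Williamson ether synthesis; the benzyl ether keeps the arene electron-rich, blocks phenoxyl chemistry in steps 5, 7 and 8, and leaves by hydrogenolysis at the end.

**Step 4**
Reactants: 6 4-(benzyloxy)-3,5-dimethoxybenzaldehyde; 7 monomethyl malonate
Product: 8 methyl (E)-3-[4-(benzyloxy)-3,5-dimethoxyphenyl]prop-2-enoate
Conditions: pyridine, piperidine (10 mol %), 95 °C
Reagents that add atoms: none
Why: Knoevenagel–Doebner condensation with decarboxylation gives the E-cinnamate directly.

**Step 5**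
Reactants: 8 methyl (E)-3-[4-(benzyloxy)-3,5-dimethoxyphenyl]prop-2-enoate (two molecules)
Product: 9 dimethyl (1S,2S,3R,4R)-3,4-bis[4-(benzyloxy)-3,5-dimethoxyphenyl]cyclobutane-1,2-dicarboxylate
Conditions: 3,3-diphenyl-1-(2-methylphenyl)tetrahydro-1H,3H-pyrrolo[1,2-c][1,3,2]oxazaborole·HNTf2 (25 mol %, antipode giving (1S,2S,3R,4R)-9), [Ir(ppy)2(dtbbpy)]PF6 (1 mol %), CH2Cl2 (0.5 M), 450 nm LED, −60 °C
Reagents that add atoms: none
Why: Proposed new method: enantioselective head-to-head homodimerisation of a simple cinnamate by Lewis-acid-gated triplet sensitisation – binding of the oxazaborolidinium ion to the ester carbonyl lowers the triplet energy to within reach of the sensitiser (about 49 kcal/mol) while free 8 (about 55 kcal/mol) stays dark, so only the bound, face-shielded ester is excited, its α-carbon attacks the α-carbon of a free molecule of 8 from the open face (C8–C8' bond, both centres set as S,S and trans), and the doubly benzylic 1,4-diradical closes to the least crowded all-trans cyclobutane (epimers at C7/C7' do no harm because that bond is cut in step 8); closest known reaction types are the Lewis-acid-co-catalysed enantioselective crossed [2+2] photocycloaddition of cinnamates with styrenes and the racemic iridium-sensitised dimerisation of cinnamates to δ-truxinates.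

**Step 6**
Reactants: 9 dimethyl (1S,2S,3R,4R)-3,4-bis[4-(benzyloxy)-3,5-dimethoxyphenyl]cyclobutane-1,2-dicarboxylate
Product: 10 {(1S,2S,3R,4R)-3,4-bis[4-(benzyloxy)-3,5-dimethoxyphenyl]cyclobutane-1,2-diyl}dimethanol
Conditions: LiAlH4, THF, 0 °C to rt; aqueous work-up
Reagents that add atoms: none
Why: Hydride reduction of both esters is fast at 0 °C, so the α-centres C8 and C8' are not epimerised and the benzyl and methyl ethers are untouched.

**Step 7**
Reactants: 10 {(1S,2S,3R,4R)-3,4-bis[4-(benzyloxy)-3,5-dimethoxyphenyl]cyclobutane-1,2-diyl}dimethanol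
Product: 12 sodium {(1S,2S,3R,4R)-3,4-bis[4-(benzyloxy)-3,5-dimethoxyphenyl]-2-(hydroxymethyl)cyclobutyl}methyl sulfate, via pyridinium monosulfate 11 (not isolated)
Conditions: SO3·pyridine (1.0 equiv, slow addition), pyridine/CH2Cl2, 0 °C; aq NaHCO3; chromatography, recovered 10 recycled
Reagents that add atoms: sulfur trioxide–pyridine complex O=S(=O)([O-])[n+]1ccccc1; sodium hydrogencarbonate [Na+].OC([O-])=O
Why: O-sulfation of a primary alcohol with SO3·pyridine; the two CH2OH groups are exchanged by the C2 axis, so monosulfation gives a single compound without any site-selectivity problem (the sulfated arm defines C9'), and limiting reagent plus recycling handles the statistical mixture.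

**Step 8**
Reactants: 12 sodium {(1S,2S,3R,4R)-3,4-bis[4-(benzyloxy)-3,5-dimethoxyphenyl]-2-(hydroxymethyl)cyclobutyl}methyl sulfate
Product: 14 sodium {(1R,2S,3S)-7-(benzyloxy)-1-[4-(benzyloxy)-3,5-dimethoxyphenyl]-3-(hydroxymethyl)-6,8-dimethoxy-1,2,3,4-tetrahydronaphthalen-2-yl}methyl sulfate, via tetrahydrofuran sulfate 13 (not isolated)
Conditions: 9-mesityl-10-methylacridinium tetrafluoroborate (5 mol %), PhSSPh (20 mol %), ClCH2CH2Cl/(CF3)2CHOH 9:1 (0.005 M), 450 nm LED, 0 °C; then TfOH (10 mol %), 0 °C to rt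
Reagents that add atoms: none
Why: Proposed new method: redox-neutral, hole-catalysed ring expansion of a 1,2-diarylcyclobutane to an aryltetralin – the excited acridinium (about +2.1 V vs SCE) oxidises a trialkoxyaryl ring (about +1.4 V), the strained doubly benzylic C7–C7' bond breaks to a benzylic radical/benzylic cation pair, the cationic end settles on C7' because only there can the neighbouring sulfate (six-membered contact) and the free C9 hydroxyl (five-membered ring, giving 13 after thiol H-atom transfer to the C7 radical) reach it, these intramolecular traps together with high dilution outrun C8–C8' scission and re-dimerisation so C8 and C8' keep their configuration, and catalytic acid then re-ionises the C7'–O bond so that the ortho carbon of ring A (ortho and para to OMe) closes ring B through a chair-like transition state that puts the aryl group trans to C9' (7'R), the net result being migration of C7' from C7 to the ring-A ortho carbon; closest known reaction types are the radical-cation cleavage and 1,3-shift of 1,2-diarylcyclobutanes, the acridinium/disulfide dimerisation of styrenes to tetralins, anti-Markovnikov hydroetherification, and the acid cyclisation of lariciresinol-type ethers to aryltetralins.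

**Step 9**
Reactants: 14 sodium {(1R,2S,3S)-7-(benzyloxy)-1-[4-(benzyloxy)-3,5-dimethoxyphenyl]-3-(hydroxymethyl)-6,8-dimethoxy-1,2,3,4-tetrahydronaphthalen-2-yl}methyl sulfate
Product: 16 {(1R,2S,3S)-7-hydroxy-1-(4-hydroxy-3,5-dimethoxyphenyl)-3-(hydroxymethyl)-6,8-dimethoxy-1,2,3,4-tetrahydronaphthalen-2-yl}methyl hydrogen sulfate, via debenzylated sodium sulfate 15 (not isolated)
Conditions: H2 (1 atm), Pd/C (10 wt %), MeOH, rt; filter; aq HCl (1.0 equiv), 0 °C; C18 desalting, freeze-drying
Reagents that add atoms: none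
Why: Catalytic hydrogenolysis removes both aryl benzyl ethers without touching the alkyl sulfate salt, the methyl ethers or the three stereocentres, and one equivalent of acid turns the salt into the hydrogen sulfate as drawn.

**Compound list**
1 | p-cresol | Cc1ccc(O)cc1 | starting material
2 | 2,6-dibromo-4-methylphenol | Cc1cc(Br)c(O)c(Br)c1 | intermediate
3 | 2,6-dibromo-4-(dibromomethyl)phenol | BrC(Br)c1cc(Br)c(O)c(Br)c1 | intermediate
4 | 3,5-dibromo-4-hydroxybenzaldehyde | O=Cc1cc(Br)c(O)c(Br)c1 | intermediate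
5 | syringaldehyde (4-hydroxy-3,5-dimethoxybenzaldehyde) | COc1cc(C=O)cc(OC)c1O | intermediate
6 | 4-(benzyloxy)-3,5-dimethoxybenzaldehyde | COc1cc(C=O)cc(OC)c1OCc1ccccc1 | intermediate
7 | monomethyl malonate (3-methoxy-3-oxopropanoic acid) | COC(=O)CC(=O)O | starting material
8 | methyl (E)-3-[4-(benzyloxy)-3,5-dimethoxyphenyl]prop-2-enoate | COC(=O)/C=C/c1cc(OC)c(OCc2ccccc2)c(OC)c1 | intermediate
9 | dimethyl (1S,2S,3R,4R)-3,4-bis[4-(benzyloxy)-3,5-dimethoxyphenyl]cyclobutane-1,2-dicarboxylate (all-trans, C2-symmetric) | COC(=O)[C@@H]1[C@@H](C(=O)OC)[C@H](c2cc(OC)c(OCc3ccccc3)c(OC)c2)[C@H]1c1cc(OC)c(OCc2ccccc2)c(OC)c1 | intermediate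
10 | {(1S,2S,3R,4R)-3,4-bis[4-(benzyloxy)-3,5-dimethoxyphenyl]cyclobutane-1,2-diyl}dimethanol | OC[C@@H]1[C@@H](CO)[C@H](c2cc(OC)c(OCc3ccccc3)c(OC)c2)[C@H]1c1cc(OC)c(OCc2ccccc2)c(OC)c1 | intermediate
11 | pyridinium {(1S,2S,3R,4R)-3,4-bis[4-(benzyloxy)-3,5-dimethoxyphenyl]-2-(hydroxymethyl)cyclobutyl}methyl sulfate | OC[C@@H]1[C@@H](COS(=O)(=O)[O-])[C@H](c2cc(OC)c(OCc3ccccc3)c(OC)c2)[C@H]1c1cc(OC)c(OCc2ccccc2)c(OC)c1.c1cc[nH+]cc1 | intermediate
12 | sodium {(1S,2S,3R,4R)-3,4-bis[4-(benzyloxy)-3,5-dimethoxyphenyl]-2-(hydroxymethyl)cyclobutyl}methyl sulfate | OC[C@@H]1[C@@H](COS(=O)(=O)[O-])[C@H](c2cc(OC)c(OCc3ccccc3)c(OC)c2)[C@H]1c1cc(OC)c(OCc2ccccc2)c(OC)c1.[Na+] | intermediate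
13 | sodium {(2R,3S,4S)-2-[4-(benzyloxy)-3,5-dimethoxyphenyl]-4-[4-(benzyloxy)-3,5-dimethoxybenzyl]tetrahydrofuran-3-yl}methyl sulfate (2,3-trans, 3,4-cis) | [Na+].[O-]S(=O)(=O)OC[C@H]1[C@H](c2cc(OC)c(OCc3ccccc3)c(OC)c2)OC[C@H]1Cc1cc(OC)c(OCc2ccccc2)c(OC)c1 | intermediate
14 | sodium {(1R,2S,3S)-7-(benzyloxy)-1-[4-(benzyloxy)-3,5-dimethoxyphenyl]-3-(hydroxymethyl)-6,8-dimethoxy-1,2,3,4-tetrahydronaphthalen-2-yl}methyl sulfate | COc1cc([C@@H]2c3c(cc(OC)c(OCc4ccccc4)c3OC)C[C@H](CO)[C@H]2COS(=O)(=O)[O-])cc(OC)c1OCc1ccccc1.[Na+] | intermediate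
15 | sodium {(1R,2S,3S)-7-hydroxy-1-(4-hydroxy-3,5-dimethoxyphenyl)-3-(hydroxymethyl)-6,8-dimethoxy-1,2,3,4-tetrahydronaphthalen-2-yl}methyl sulfate | COc1cc([C@@H]2c3c(cc(OC)c(O)c3OC)C[C@H](CO)[C@H]2COS(=O)(=O)[O-])cc(OC)c1O.[Na+] | intermediate
16 | {(1R,2S,3S)-7-hydroxy-1-(4-hydroxy-3,5-dimethoxyphenyl)-3-(hydroxymethyl)-6,8-dimethoxy-1,2,3,4-tetrahydronaphthalen-2-yl}methyl hydrogen sulfate (CNP0111670.1) | COc1cc([C@@H]2c3c(cc(OC)c(O)c3OC)C[C@H](CO)[C@H]2COS(=O)(=O)O)cc(OC)c1O | target

**Total step count:** 9. **Longest linear sequence:** 9 (steps 1–9; step 5 joins two molecules of 8).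

**Three steps most likely to fail**

Step 5 (new method). The risks are slow dimerisation of the bound triplet with a second cinnamate, or low ee. The fallback is the known auxiliary-tethered photodimerisation; it sets out from 8 and comes back at 10.
- Saponification (LiOH, THF/H2O) gives (E)-3-[4-(benzyloxy)-3,5-dimethoxyphenyl]prop-2-enoic acid F1.
- Two equivalents of F1 are esterified (EDC·HCl, DMAP, CH2Cl2) with the recoverable C2-symmetric auxiliary trans-2,2-dimethyl-1,3-dioxolane-4,5-dimethanol (the appropriate enantiomer for (1S,2S,3R,4R)-10) to give the tethered dicinnamate F2.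
- Dilute irradiation (above 300 nm, or thioxanthone-sensitised) closes the cyclobutane intramolecularly under control of the tether, giving the ten-membered all-trans truxinate dilactone F3. F3 is purified by crystallisation.
- LiAlH4 reduction of F3 gives 10 and returns the auxiliary.

Step 7 (statistical monosulfation, at most about half conversion to 12 per pass). The fallback replaces statistics by protection; it sets out from 10 and comes back at 12.
- The monosodium alkoxide (NaH 1.0 equiv, THF) is silylated with TBSCl to the mono-TBS ether F4.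
- The remaining hydroxyl is sulfated (excess SO3·pyridine, then NaHCO3) to the silyl ether sulfate F5.
- Aqueous HF in MeCN followed by NaHCO3 removes the silyl group and gives 12.

Step 8 (new method). The risks are cycloreversion, the wrong direction of expansion, or side reactions of the radical cation. The fallback uses only known chemistry; it sets out from 10 and comes back at 14 by way of 13.
- Catalytic hydrogenolysis (H2 5 bar, Pd/C, EtOH/AcOH, 60 °C) cleaves the strained doubly benzylic C7–C7' bond and both benzyl ethers, giving (2S,3S)-5,5'-dimethoxysecoisolariciresinol F6.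
- One equivalent of DDQ (dioxane, rt) forms the p-quinone methide. The C9 hydroxyl traps it to give (2R,3S,4S)-5,5'-dimethoxylariciresinol F7, in which only C9'–OH is left free.
- BnBr/K2CO3 (acetone) protects the two phenols to the dibenzyl ether F8.
- SO3·pyridine then NaHCO3 gives 13, now isolated.
- CF3CO2H in CH2Cl2 (0 °C) effects the established benzylic ionisation/Friedel–Crafts closure to 14.

**Further compounds**
F1 | step 5 | (E)-3-[4-(benzyloxy)-3,5-dimethoxyphenyl]prop-2-enoic acid | OC(=O)/C=C/c1cc(OC)c(OCc2ccccc2)c(OC)c1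
F2 | step 5 | (trans-2,2-dimethyl-1,3-dioxolane-4,5-diyl)bis(methylene) bis{(E)-3-[4-(benzyloxy)-3,5-dimethoxyphenyl]prop-2-enoate} (one enantiomer; auxiliary stereocentres left unspecified in the SMILES of F2 and F3) | CC1(C)OC(COC(=O)/C=C/c2cc(OC)c(OCc3ccccc3)c(OC)c2)C(COC(=O)/C=C/c2cc(OC)c(OCc3ccccc3)c(OC)c2)O1
F3 | step 5 | ten-membered dilactone of the (1S,2S,3R,4R)-3,4-diarylcyclobutane-1,2-dicarboxylic acid with trans-2,2-dimethyl-1,3-dioxolane-4,5-dimethanol | CC1(C)OC2COC(=O)[C@H]3[C@H](c4cc(OC)c(OCc5ccccc5)c(OC)c4)[C@@H](c4cc(OC)c(OCc5ccccc5)c(OC)c4)[C@@H]3C(=O)OCC2O1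
F4 | step 7 | {(1S,2S,3R,4R)-3,4-bis[4-(benzyloxy)-3,5-dimethoxyphenyl]-2-[(tert-butyldimethylsilyloxy)methyl]cyclobutyl}methanol | CC(C)(C)[Si](C)(C)OC[C@@H]1[C@@H](CO)[C@H](c2cc(OC)c(OCc3ccccc3)c(OC)c2)[C@H]1c1cc(OC)c(OCc2ccccc2)c(OC)c1
F5 | step 7 | sodium {(1S,2S,3R,4R)-3,4-bis[4-(benzyloxy)-3,5-dimethoxyphenyl]-2-[(tert-butyldimethylsilyloxy)methyl]cyclobutyl}methyl sulfate | CC(C)(C)[Si](C)(C)OC[C@@H]1[C@@H](COS(=O)(=O)[O-])[C@H](c2cc(OC)c(OCc3ccccc3)c(OC)c2)[C@H]1c1cc(OC)c(OCc2ccccc2)c(OC)c1.[Na+]
F6 | step 8 | (2S,3S)-2,3-bis(4-hydroxy-3,5-dimethoxybenzyl)butane-1,4-diol (5,5'-dimethoxysecoisolariciresinol) | OC[C@@H](Cc1cc(OC)c(O)c(OC)c1)[C@@H](CO)Cc1cc(OC)c(O)c(OC)c1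
F7 | step 8 | (2R,3S,4S)-5,5'-dimethoxylariciresinol | OC[C@H]1[C@H](c2cc(OC)c(O)c(OC)c2)OC[C@H]1Cc1cc(OC)c(O)c(OC)c1
F8 | step 8 | (2R,3S,4S)-5,5'-dimethoxylariciresinol 4,4'-dibenzyl ether | OC[C@H]1[C@H](c2cc(OC)c(OCc3ccccc3)c(OC)c2)OC[C@H]1Cc1cc(OC)c(OCc2ccccc2)c(OC)c1
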